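(All runs are simulated from invented constants; scatter was added.)

In the first hours Thursday's flask loses its substrate, and I want to know what that leaves standing when I look at 15 h.

common to all: substrate 0.065 M
- Thursday's: first nucleophile 0.13 M; second nucleophile 0.0455 M; temperature 20 °C; the very flask that is asked about, followed so far
- Friday's: first nucleophile 0.13 M; second nucleophile 0.030 M; temperature 26 °C; run made earlier
- flask: first nucleophile 0.130 M; second nucleophile 0.0455 M; temperature 20 °C; time 15 h

- Thursday's (time / h: target / %, substrate / %): 2.00: 60, 2; 4.00: 60, 0; 5.00: 63, 0; 8.00: 64, 0; 10.0: 63, 0
- Friday's (time / h: target / %, substrate / %): 0.500: 57, 19; 0.833: 63, 6; 1.50: 74, 1; 3.00: 68, 0; 6.00: 69, 4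

(standard deviation of a reading: 2 percentage points)

- percentages count the substrate that a species holds: one side product counts as two
- what is taken out of target is counted as made
- what may be going on: first nucleophile + intermediate -> target; substrate + intermediate -> side product; second nucleophile + intermediate -> other capture product; substrate -> intermediate; intermediate -> solvolysis product
- additions bring no volume worth counting

- blue: at 15 h add first nucleophile, 100% of the amount charged, then wait 30 h
- amber: at 15 h raise the temperature by 15 K, then wait 30 h
- violet: at 15 h take out 90% of the target then present, then wait 30 h
- teal: change nothing and wait 30 h more

- target, in percent of the substrate first charged, at 15 h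
- the option that brings most further target ("none" if no option brings more than 2 percentage points) (blue / amber / violet / teal / none)
- target present, with what was taken out counted in, in percent of the substrate first charged, after blue
- target present, with what was taken out counted in, in percent of the substrate first charged, after teal

The first clock I can read is the substrate's. Thursday's reading of 2% at 2.00 h gives, with the wide scatter of so small a reading, a rate of about 1.96 h⁻¹ and a half-life of 0.354 h, far shorter than the wait to 15 h.

The intermediate has no reading of its own, so I look at it through the target. At that same reading Thursday's target is 61.2% of the substrate consumed, and the later readings level at 62.5%. So, within the scatter, capture keeps step with the loss of substrate, and I see no stock of intermediate waiting.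

The wait after that is empty: from 4.00 h Thursday's substrate reads 0%, and no listed step turns a product back. What remains is how the intermediate divided while it lasted. Against the substrate charge, this flask holds 2.00 of first nucleophile and 0.700 of second. I therefore name the split, a selectivity factor: target over everything else the substrate became, multiplied by the charge of second nucleophile over the charge of first nucleophile. Here it is 0.583. The small losses stay inside the remainder as a correction I don't separate. My own reckoning for 15 h is the plateau, with no option moving it.

The forecast gives 62%, within 60% to 64.5%, best option none, 62% after blue and 62% after teal, on the ground that “nothing can feed more target”. My plateau lies 0.5 percentage points above its figure, less than the scatter of a reading.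

The flask holds 61.9% of target at 15 h; the best option is none, blue gives 61.9% and teal 61.9%.

    first nucleophile + intermediate → target (k = 0.0246 L mol⁻¹ s⁻¹, Ea = 70.0 kJ mol⁻¹)
    substrate + intermediate → side product (k = 1.41 × 10⁻⁴ L mol⁻¹ s⁻¹, Ea = 65.0 kJ mol⁻¹)
    second nucleophile + intermediate → other capture product (k = 0.0438 L mol⁻¹ s⁻¹, Ea = 47.0 kJ mol⁻¹)
    substrate → intermediate (k = 4.80 × 10⁻⁴ s⁻¹, Ea = 80.0 kJ mol⁻¹)
    intermediate → solvolysis product (k = 1.76 × 10⁻⁴ s⁻¹, Ea = 91.0 kJ mol⁻¹)
    (constants at 20 °C)

The step to target has 91% of its turnover behind it by 1.50 h, far earlier than the look at 15 h, and this flask still holds 61.9% at 150 h. Reckoned from the 61.9% in this flask, the split is 0.569. Carried from the plateau to a neighbour charged with 0.11 M of second nucleophile, the split gives 40.8% of target, and that neighbour holds 40.8%.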